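## Retrosynthetic overview
1. The target comes from its tris(aryl TIPS) ether by buffered fluoride. The acetate goes onto the free C‑3 carbinol just before that, after selective removal of a C‑3 TES ether.
2. The (E)‑C6=C7 bond is made by Julia–Kocienski olefination of a C1–C6 phenyltetrazolyl sulfone with 4‑(TIPSO)benzaldehyde.
3. The sulfone comes from the primary alcohol obtained by anti‑Markovnikov hydroboration of a TES‑protected homoallylic alcohol (C4–C6 are the former allyl unit).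
4. The key C3–C4 bond and the only stereocentre are set by Brown asymmetric allylation of 3‑[3,4‑bis(TIPSO)phenyl]propanal.
5. The aldehyde comes from dihydrocaffeic acid. No ring is formed; both arenes are bought.

Assumption: the stereocentre in the SMILES is C‑3 of the heptene chain and reads (S), and the alkene is (E). "(−)‑Ipc2BOMe" means the enantiomer made from (+)‑α‑pinene (dIpc series).

## Route

Step 1
Reactants: 1 3‑(3,4‑dihydroxyphenyl)propanoic acid (dihydrocaffeic acid)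
Product: 2 methyl 3‑(3,4‑dihydroxyphenyl)propanoate
Conditions: MeOH, cat. H2SO4, reflux
Reagents that add atoms: methanol, CO
Why: Fischer esterification in excess methanol goes to completion, and the acidic medium keeps the catechol from autoxidising.

Step 2
Reactants: 2 methyl 3‑(3,4‑dihydroxyphenyl)propanoate
Product: 3 methyl 3‑[3,4‑bis(triisopropylsilyloxy)phenyl]propanoate
Conditions: TIPSCl (2.5 equiv), imidazole (5 equiv), cat. DMAP, DMF, rt → 40 °C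
Reagents that add atoms: chlorotriisopropylsilane, CC(C)[Si](Cl)(C(C)C)C(C)C
Why: Imidazole‑promoted O‑silylation gives aryl TIPS ethers, which withstand the later hydride, peroxide/perborate, KHMDS and mild‑acid steps far better than aryl TBS ethers yet still fall to fluoride.

Step 3
Reactants: 3 methyl 3‑[3,4‑bis(triisopropylsilyloxy)phenyl]propanoate
Product: 4 3‑[3,4‑bis(triisopropylsilyloxy)phenyl]propan‑1‑ol
Conditions: DIBAL‑H (2.5 equiv), CH2Cl2, −78 → 0 °C; aq. Rochelle salt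
Reagents that add atoms: none
Why: Full DIBAL‑H ester reduction to the alcohol avoids the unreliable one‑step stop at the aldehyde and leaves aryl silyl ethers untouched.

Step 4
Reactants: 4 3‑[3,4‑bis(triisopropylsilyloxy)phenyl]propan‑1‑ol
Product: 5 3‑[3,4‑bis(triisopropylsilyloxy)phenyl]propanal
Conditions: TEMPO (10 mol %), PhI(OAc)2 (1.1 equiv), CH2Cl2, rt
Reagents that add atoms: none
Why: The TEMPO/PhI(OAc)2 (Piancatelli–Margarita) oxidation stops cleanly at the aldehyde under nearly neutral conditions that the silyl‑protected catechol tolerates.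

Step 5
Reactants: 5 3‑[3,4‑bis(triisopropylsilyloxy)phenyl]propanal; 6 allylmagnesium bromide; 7 (−)‑B‑methoxydiisopinocampheylborane
Product: 10 (3R)‑1‑[3,4‑bis(triisopropylsilyloxy)phenyl]hex‑5‑en‑3‑ol, via dIpc2B‑allyl reagent 8 (not isolated), via homoallyl borinate 9 (not isolated)
Conditions: 7 + 6, Et2O, −78 °C → rt, 1 h; recool to −78 °C (−100 °C after filtering off Mg salts for highest ee), add 5, 3 h; then MeOH, pH 7 phosphate buffer, 30 % H2O2, 0 °C → rt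
Reagents that add atoms: none
Why: In this Brown asymmetric carbonyl allylation the allyl group is delivered through a closed chair Zimmerman–Traxler transition state, and the dIpc ligands direct it to the Si face of unbranched aliphatic aldehydes, setting C‑3 as (R) here (allyl outranks CH2CH2Ar) in typically 92–96 % ee, while the buffered peroxide work‑up spares the aryl silyl ethers.

Step 6
Reactants: 10 (3R)‑1‑[3,4‑bis(triisopropylsilyloxy)phenyl]hex‑5‑en‑3‑ol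
Product: 11 {[(3R)‑1‑[3,4‑bis(triisopropylsilyloxy)phenyl]hex‑5‑en‑3‑yl]oxy}triethylsilane
Conditions: TESCl (1.3 equiv), imidazole (2.5 equiv), CH2Cl2, 0 °C → rt
Reagents that add atoms: chlorotriethylsilane, CC[Si](Cl)(CC)CC
Why: O‑silylation leaves the C–O bond of the stereocentre untouched, and the alkyl TES ether survives borane, Mitsunobu, buffered peracid and KHMDS but can later be removed by mild acid without harming aryl TIPS ethers.

Step 7
Reactants: 11 {[(3R)‑1‑[3,4‑bis(triisopropylsilyloxy)phenyl]hex‑5‑en‑3‑yl]oxy}triethylsilane; 12 9‑borabicyclo[3.3.1]nonane (9‑BBN)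
Product: 14 (4R)‑6‑[3,4‑bis(triisopropylsilyloxy)phenyl]‑4‑(triethylsilyloxy)hexan‑1‑ol, via B‑alkyl‑9‑BBN adduct 13 (not isolated)
Conditions: 9‑BBN (1.5 equiv, 0.5 M in THF), 0 °C → rt; then H2O, NaBO3·4H2O (5 equiv), rt
Reagents that add atoms: sodium perborate (used as the tetrahydrate), [Na+].[O-]OB=O
Why: In this Brown hydroboration–oxidation the bulky 9‑BBN adds anti‑Markovnikov to the terminal alkene (>99:1), and perborate oxidises the C–B bond without the strong NaOH that endangers aryl silyl ethers.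

Step 8
Reactants: 14 (4R)‑6‑[3,4‑bis(triisopropylsilyloxy)phenyl]‑4‑(triethylsilyloxy)hexan‑1‑ol
Product: 15 5‑{[(4R)‑6‑[3,4‑bis(triisopropylsilyloxy)phenyl]‑4‑(triethylsilyloxy)hexyl]sulfanyl}‑1‑phenyl‑1H‑tetrazole
Conditions: 1‑phenyl‑1H‑tetrazole‑5‑thiol (1.3 equiv), PPh3 (1.3 equiv), DIAD (1.3 equiv), THF, 0 °C → rt
Reagents that add atoms: 1‑phenyl‑1H‑tetrazole‑5‑thiol, Sc1nnnn1-c1ccccc1
Why: In this Mitsunobu thioetherification the acidic thiol displaces the activated primary alcohol by SN2 under neutral conditions, far from the stereocentre.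

Step 9
Reactants: 15 5‑{[(4R)‑6‑[3,4‑bis(triisopropylsilyloxy)phenyl]‑4‑(triethylsilyloxy)hexyl]sulfanyl}‑1‑phenyl‑1H‑tetrazole
Product: 16 5‑{[(4R)‑6‑[3,4‑bis(triisopropylsilyloxy)phenyl]‑4‑(triethylsilyloxy)hexyl]sulfonyl}‑1‑phenyl‑1H‑tetrazole
Conditions: mCPBA (2.5–3 equiv) over solid NaHCO3 buffer, CH2Cl2, 0 °C → rt
Reagents that add atoms: 3‑chloroperoxybenzoic acid, OOC(=O)c1cccc(Cl)c1
Why: Peracid sulfide‑to‑sulfone oxidation is done while no alkene is present, and the bicarbonate buffer protects the TES ether.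

Step 10
Reactants: 17 4‑hydroxybenzaldehyde
Product: 18 4‑(triisopropylsilyloxy)benzaldehyde
Conditions: TIPSCl (1.2 equiv), imidazole (2.5 equiv), DMF, rt
Reagents that add atoms: chlorotriisopropylsilane, CC(C)[Si](Cl)(C(C)C)C(C)C
Why: Imidazole‑promoted O‑silylation masks the acidic phenol, so the aldehyde cannot quench the sulfonyl carbanion and all three phenols carry the same fluoride‑labile group.

Step 11
Reactants: 16 5‑{[(4R)‑6‑[3,4‑bis(triisopropylsilyloxy)phenyl]‑4‑(triethylsilyloxy)hexyl]sulfonyl}‑1‑phenyl‑1H‑tetrazole; 18 4‑(triisopropylsilyloxy)benzaldehyde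
Product: 20 {[(3S,6E)‑1‑[3,4‑bis(triisopropylsilyloxy)phenyl]‑7‑[4‑(triisopropylsilyloxy)phenyl]hept‑6‑en‑3‑yl]oxy}triethylsilane, via potassiated sulfone 19 (not isolated)
Conditions: KHMDS (1.15 equiv), DME, −60 °C, 45 min; then 18 (1.3 equiv), −60 °C → rt
Reagents that add atoms: none
Why: In this Julia–Kocienski olefination the PT‑sulfonyl carbanion adds to a non‑enolisable, electron‑rich aryl aldehyde, and Smiles rearrangement with loss of SO2 and tetrazolone gives the conjugated (E)‑alkene (typically ≥95:5), while C‑3 is untouched and its descriptor changes from R to S only because the CIP ranking changes.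

Step 12
Reactants: 20 {[(3S,6E)‑1‑[3,4‑bis(triisopropylsilyloxy)phenyl]‑7‑[4‑(triisopropylsilyloxy)phenyl]hept‑6‑en‑3‑yl]oxy}triethylsilane
Product: 21 (3S,6E)‑1‑[3,4‑bis(triisopropylsilyloxy)phenyl]‑7‑[4‑(triisopropylsilyloxy)phenyl]hept‑6‑en‑3‑ol
Conditions: PPTS (0.2 equiv), MeOH/CH2Cl2 1:1, rt
Reagents that add atoms: none
Why: Acid‑catalysed methanolysis cleaves the alkyl TES ether orders of magnitude faster than the acid‑stable aryl TIPS ethers, and PPTS is too weak to protonate the styrene.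

Step 13
Reactants: 21 (3S,6E)‑1‑[3,4‑bis(triisopropylsilyloxy)phenyl]‑7‑[4‑(triisopropylsilyloxy)phenyl]hept‑6‑en‑3‑ol
Product: 22 (3S,6E)‑1‑[3,4‑bis(triisopropylsilyloxy)phenyl]‑7‑[4‑(triisopropylsilyloxy)phenyl]hept‑6‑en‑3‑yl acetate
Conditions: Ac2O (2 equiv), pyridine, cat. DMAP, CH2Cl2, rt
Reagents that add atoms: acetic anhydride, CC(=O)OC(C)=O
Why: DMAP‑catalysed O‑acylation acylates the only free hydroxyl at oxygen, so the (S) configuration is retained.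

Step 14
Reactants: 22 (3S,6E)‑1‑[3,4‑bis(triisopropylsilyloxy)phenyl]‑7‑[4‑(triisopropylsilyloxy)phenyl]hept‑6‑en‑3‑yl acetate
Product: 23 (3S,6E)‑1‑(3,4‑dihydroxyphenyl)‑7‑(4‑hydroxyphenyl)hept‑6‑en‑3‑yl acetate (target)
Conditions: TBAF (3.6 equiv) premixed with AcOH (4 equiv), THF, 0 °C → rt, under Ar; aq. NH4Cl work‑up
Reagents that add atoms: none
Why: In this fluoride‑driven desilylation the aryl silyl ethers are excellent leaving groups, and the acetic acid buffer protonates each phenoxide at once, so the secondary acetate is neither cleaved nor transferred and the catechol is not autoxidised.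

## Compound list
1 | 3‑(3,4‑dihydroxyphenyl)propanoic acid | O=C(O)CCc1ccc(O)c(O)c1 | starting material
2 | methyl 3‑(3,4‑dihydroxyphenyl)propanoate | COC(=O)CCc1ccc(O)c(O)c1 | intermediate
3 | methyl 3‑[3,4‑bis(triisopropylsilyloxy)phenyl]propanoate | COC(=O)CCc1ccc(O[Si](C(C)C)(C(C)C)C(C)C)c(O[Si](C(C)C)(C(C)C)C(C)C)c1 | intermediate
4 | 3‑[3,4‑bis(triisopropylsilyloxy)phenyl]propan‑1‑ol | OCCCc1ccc(O[Si](C(C)C)(C(C)C)C(C)C)c(O[Si](C(C)C)(C(C)C)C(C)C)c1 | intermediate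
5 | 3‑[3,4‑bis(triisopropylsilyloxy)phenyl]propanal | O=CCCc1ccc(O[Si](C(C)C)(C(C)C)C(C)C)c(O[Si](C(C)C)(C(C)C)C(C)C)c1 | intermediate
6 | allylmagnesium bromide | C=CC[Mg]Br | starting material
7 | (−)‑B‑methoxydiisopinocampheylborane (from (+)‑α‑pinene) | COB([C@@H]1C[C@@H]2C[C@H]([C@H]1C)C2(C)C)[C@@H]1C[C@@H]2C[C@H]([C@H]1C)C2(C)C | starting material
8 | B‑allyldiisopinocampheylborane, dIpc series | C=CCB([C@@H]1C[C@@H]2C[C@H]([C@H]1C)C2(C)C)[C@@H]1C[C@@H]2C[C@H]([C@H]1C)C2(C)C | intermediate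
9 | (3R)‑1‑[3,4‑bis(triisopropylsilyloxy)phenyl]hex‑5‑en‑3‑yl diisopinocampheylborinate | O([C@@H](CC=C)CCc1ccc(O[Si](C(C)C)(C(C)C)C(C)C)c(O[Si](C(C)C)(C(C)C)C(C)C)c1)B([C@@H]1C[C@@H]2C[C@H]([C@H]1C)C2(C)C)[C@@H]1C[C@@H]2C[C@H]([C@H]1C)C2(C)C | intermediate
10 | (3R)‑1‑[3,4‑bis(triisopropylsilyloxy)phenyl]hex‑5‑en‑3‑ol | O[C@@H](CC=C)CCc1ccc(O[Si](C(C)C)(C(C)C)C(C)C)c(O[Si](C(C)C)(C(C)C)C(C)C)c1 | intermediate
11 | {[(3R)‑1‑[3,4‑bis(triisopropylsilyloxy)phenyl]hex‑5‑en‑3‑yl]oxy}triethylsilane | CC[Si](CC)(CC)O[C@@H](CC=C)CCc1ccc(O[Si](C(C)C)(C(C)C)C(C)C)c(O[Si](C(C)C)(C(C)C)C(C)C)c1 | intermediate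
12 | 9‑borabicyclo[3.3.1]nonane | B1C2CCCC1CCC2 | starting material
13 | 9‑[(4S)‑6‑[3,4‑bis(triisopropylsilyloxy)phenyl]‑4‑(triethylsilyloxy)hexyl]‑9‑borabicyclo[3.3.1]nonane | CC[Si](CC)(CC)O[C@@H](CCCB1C2CCCC1CCC2)CCc1ccc(O[Si](C(C)C)(C(C)C)C(C)C)c(O[Si](C(C)C)(C(C)C)C(C)C)c1 | intermediate
14 | (4R)‑6‑[3,4‑bis(triisopropylsilyloxy)phenyl]‑4‑(triethylsilyloxy)hexan‑1‑ol | CC[Si](CC)(CC)O[C@@H](CCCO)CCc1ccc(O[Si](C(C)C)(C(C)C)C(C)C)c(O[Si](C(C)C)(C(C)C)C(C)C)c1 | intermediate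
15 | 5‑{[(4R)‑6‑[3,4‑bis(triisopropylsilyloxy)phenyl]‑4‑(triethylsilyloxy)hexyl]sulfanyl}‑1‑phenyl‑1H‑tetrazole | CC[Si](CC)(CC)O[C@@H](CCCSc1nnnn1-c1ccccc1)CCc1ccc(O[Si](C(C)C)(C(C)C)C(C)C)c(O[Si](C(C)C)(C(C)C)C(C)C)c1 | intermediate
16 | 5‑{[(4R)‑6‑[3,4‑bis(triisopropylsilyloxy)phenyl]‑4‑(triethylsilyloxy)hexyl]sulfonyl}‑1‑phenyl‑1H‑tetrazole | CC[Si](CC)(CC)O[C@@H](CCCS(=O)(=O)c1nnnn1-c1ccccc1)CCc1ccc(O[Si](C(C)C)(C(C)C)C(C)C)c(O[Si](C(C)C)(C(C)C)C(C)C)c1 | intermediate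
17 | 4‑hydroxybenzaldehyde | O=Cc1ccc(O)cc1 | starting material
18 | 4‑(triisopropylsilyloxy)benzaldehyde | O=Cc1ccc(O[Si](C(C)C)(C(C)C)C(C)C)cc1 | intermediate
19 | potassium α‑sulfonyl carbanion of 16 (4R) | [K+].CC[Si](CC)(CC)O[C@@H](CC[CH-]S(=O)(=O)c1nnnn1-c1ccccc1)CCc1ccc(O[Si](C(C)C)(C(C)C)C(C)C)c(O[Si](C(C)C)(C(C)C)C(C)C)c1 | intermediate
20 | {[(3S,6E)‑1‑[3,4‑bis(triisopropylsilyloxy)phenyl]‑7‑[4‑(triisopropylsilyloxy)phenyl]hept‑6‑en‑3‑yl]oxy}triethylsilane | CC[Si](CC)(CC)O[C@@H](CC/C=C/c1ccc(O[Si](C(C)C)(C(C)C)C(C)C)cc1)CCc1ccc(O[Si](C(C)C)(C(C)C)C(C)C)c(O[Si](C(C)C)(C(C)C)C(C)C)c1 | intermediate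
21 | (3S,6E)‑1‑[3,4‑bis(triisopropylsilyloxy)phenyl]‑7‑[4‑(triisopropylsilyloxy)phenyl]hept‑6‑en‑3‑ol | O[C@@H](CC/C=C/c1ccc(O[Si](C(C)C)(C(C)C)C(C)C)cc1)CCc1ccc(O[Si](C(C)C)(C(C)C)C(C)C)c(O[Si](C(C)C)(C(C)C)C(C)C)c1 | intermediate
22 | (3S,6E)‑1‑[3,4‑bis(triisopropylsilyloxy)phenyl]‑7‑[4‑(triisopropylsilyloxy)phenyl]hept‑6‑en‑3‑yl acetate | CC(=O)O[C@@H](CC/C=C/c1ccc(O[Si](C(C)C)(C(C)C)C(C)C)cc1)CCc1ccc(O[Si](C(C)C)(C(C)C)C(C)C)c(O[Si](C(C)C)(C(C)C)C(C)C)c1 | intermediate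
23 | (3S,6E)‑1‑(3,4‑dihydroxyphenyl)‑7‑(4‑hydroxyphenyl)hept‑6‑en‑3‑yl acetate | CC(=O)O[C@@H](CC/C=C/c1ccc(O)cc1)CCc1ccc(O)c(O)c1 | target

## Step count and risks
Total step count: 14. Longest linear sequence: 13 (steps 1–9 and 11–14); step 10 is the one‑step side branch.

**Risk 1, step 5 (ee below specification, or trouble removing the Ipc residues).**
- The fallback sets out from 3 and returns at 11. The stereocentre is then set by asymmetric hydrogenation instead of allylboration.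
- Crossed Claisen condensation of 3 with the lithium enolate of tert‑butyl acetate (LDA, THF, −78 → −20 °C) gives tert‑butyl 5‑[3,4‑bis(triisopropylsilyloxy)phenyl]‑3‑oxopentanoate F1.
- Noyori hydrogenation (RuCl2[(R)‑BINAP], H2 10 bar, MeOH, 50 °C) gives tert‑butyl (3R)‑5‑[3,4‑bis(triisopropylsilyloxy)phenyl]‑3‑hydroxypentanoate F2 in ≥97 % ee. The sense is the same as methyl acetoacetate → (R)‑3‑hydroxybutanoate.
- TESCl/imidazole gives tert‑butyl (3R)‑5‑[3,4‑bis(triisopropylsilyloxy)phenyl]‑3‑(triethylsilyloxy)pentanoate F3.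
- DIBAL‑H (2.5 equiv) gives (3R)‑5‑[3,4‑bis(triisopropylsilyloxy)phenyl]‑3‑(triethylsilyloxy)pentan‑1‑ol F4.
- TEMPO/PhI(OAc)2 gives (3R)‑5‑[3,4‑bis(triisopropylsilyloxy)phenyl]‑3‑(triethylsilyloxy)pentanal F5.
- Wittig methylenation (Ph3P=CH2, THF, −78 → 0 °C) delivers 11.

**Risk 2, step 11 (low E/Z ratio or poor conversion).**
- The fallback sets out from 14 and 18 and returns at 20, with the polarity of the olefination reversed.
- TEMPO/PhI(OAc)2 oxidation of 14 gives (4R)‑6‑[3,4‑bis(triisopropylsilyloxy)phenyl]‑4‑(triethylsilyloxy)hexanal F6.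
- In parallel, NaBH4 reduction of 18 gives [4‑(triisopropylsilyloxy)phenyl]methanol F7.
- Appel bromination (CBr4, PPh3, CH2Cl2, 0 °C) gives 4‑(triisopropylsilyloxy)benzyl bromide F8.
- Michaelis–Arbuzov reaction with P(OEt)3 (neat, 130 °C) gives diethyl [4‑(triisopropylsilyloxy)benzyl]phosphonate F9.
- Horner–Wadsworth–Emmons reaction of F9 (KHMDS, THF, −78 → 0 °C) with F6, warmed to rt, gives the (E)‑styrene 20.

**Risk 3, step 14 (acetate loss or transfer to a phenoxide, or catechol oxidation).**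
- The fallback sets out from 20 and returns at 23. It removes all silicon before any acetate is present.
- Excess TBAF (or Et3N·3HF) in THF under Ar gives (3S,6E)‑1‑(3,4‑dihydroxyphenyl)‑7‑(4‑hydroxyphenyl)hept‑6‑en‑3‑ol F10.
- Ac2O/pyridine/DMAP gives the stable, easily purified (3S,6E)‑1‑(3,4‑diacetoxyphenyl)‑7‑(4‑acetoxyphenyl)hept‑6‑en‑3‑yl acetate F11.
- Neutral, chemoselective hydrolysis of the three aryl acetates (NH4OAc, MeOH/H2O 4:1, rt, under Ar) leaves the much less electrophilic secondary alkyl acetate in place and gives 23.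

## Further compounds
F1 | step 5 | tert‑butyl 5‑[3,4‑bis(triisopropylsilyloxy)phenyl]‑3‑oxopentanoate | CC(C)(C)OC(=O)CC(=O)CCc1ccc(O[Si](C(C)C)(C(C)C)C(C)C)c(O[Si](C(C)C)(C(C)C)C(C)C)c1
F2 | step 5 | tert‑butyl (3R)‑5‑[3,4‑bis(triisopropylsilyloxy)phenyl]‑3‑hydroxypentanoate | O[C@@H](CC(=O)OC(C)(C)C)CCc1ccc(O[Si](C(C)C)(C(C)C)C(C)C)c(O[Si](C(C)C)(C(C)C)C(C)C)c1
F3 | step 5 | tert‑butyl (3R)‑5‑[3,4‑bis(triisopropylsilyloxy)phenyl]‑3‑(triethylsilyloxy)pentanoate | CC[Si](CC)(CC)O[C@@H](CC(=O)OC(C)(C)C)CCc1ccc(O[Si](C(C)C)(C(C)C)C(C)C)c(O[Si](C(C)C)(C(C)C)C(C)C)c1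
F4 | step 5 | (3R)‑5‑[3,4‑bis(triisopropylsilyloxy)phenyl]‑3‑(triethylsilyloxy)pentan‑1‑ol | CC[Si](CC)(CC)O[C@@H](CCO)CCc1ccc(O[Si](C(C)C)(C(C)C)C(C)C)c(O[Si](C(C)C)(C(C)C)C(C)C)c1
F5 | step 5 | (3R)‑5‑[3,4‑bis(triisopropylsilyloxy)phenyl]‑3‑(triethylsilyloxy)pentanal | CC[Si](CC)(CC)O[C@@H](CC=O)CCc1ccc(O[Si](C(C)C)(C(C)C)C(C)C)c(O[Si](C(C)C)(C(C)C)C(C)C)c1
F6 | step 11 | (4R)‑6‑[3,4‑bis(triisopropylsilyloxy)phenyl]‑4‑(triethylsilyloxy)hexanal | CC[Si](CC)(CC)O[C@@H](CCC=O)CCc1ccc(O[Si](C(C)C)(C(C)C)C(C)C)c(O[Si](C(C)C)(C(C)C)C(C)C)c1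
F7 | step 11 | [4‑(triisopropylsilyloxy)phenyl]methanol | OCc1ccc(O[Si](C(C)C)(C(C)C)C(C)C)cc1
F8 | step 11 | 4‑(triisopropylsilyloxy)benzyl bromide | BrCc1ccc(O[Si](C(C)C)(C(C)C)C(C)C)cc1
F9 | step 11 | diethyl [4‑(triisopropylsilyloxy)benzyl]phosphonate | CCOP(=O)(OCC)Cc1ccc(O[Si](C(C)C)(C(C)C)C(C)C)cc1
F10 | step 14 | (3S,6E)‑1‑(3,4‑dihydroxyphenyl)‑7‑(4‑hydroxyphenyl)hept‑6‑en‑3‑ol | O[C@@H](CC/C=C/c1ccc(O)cc1)CCc1ccc(O)c(O)c1
F11 | step 14 | (3S,6E)‑1‑(3,4‑diacetoxyphenyl)‑7‑(4‑acetoxyphenyl)hept‑6‑en‑3‑yl acetate | CC(=O)O[C@@H](CC/C=C/c1ccc(OC(C)=O)cc1)CCc1ccc(OC(C)=O)c(OC(C)=O)c1
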